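## Retrosynthetic overview

1. The target (6S,7S,10S,11R,12S,14S,15R; 2E,8E) comes from its 7-hydroxy, tris-silylated macrolactam by carbamoylation and desilylation. The 19-membered lactam is the only ring formed and is closed last, by intramolecular Cu-catalysed N-arylation of the C1 primary amide with the C20 aryl bromide.
2. The seco chain is cut at C7–C8: an (E)-vinylzinc from a C8–C21 methyl-alkyne (hydrozirconation) adds to a C1–C7 α-methoxy aldehyde under chelation control (7S).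
3. The C8–C21 alkyne: C10/C11 from a matched allenylstannane addition to a C11 α-methoxy aldehyde; C12 from catalytic asymmetric allylation, O-methylation, alkene isomerisation and ozonolysis; C14/C15 from catalytic (Z)-crotylboration of 3-bromo-5-silyloxybenzaldehyde.
4. The C1–C7 aldehyde comes from (S)-5-oxotetrahydrofuran-2-carboxylic acid (chiral pool, C6) by lactol Wittig olefination. The allenylstannane comes from pent-3-yn-2-one by asymmetric transfer hydrogenation and anti-SN2′ stannylation.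
5. Ring order: arene bought, acyclic assembly, macrolactam.

Assumptions: positions use geldanamycin-type numbering (C1 amide carbonyl, C15 benzylic carbinol, C16–C21 arene, N on C20); Ar = 3-bromo-5-[(triisopropylsilyl)oxy]phenyl, TBS = tert-butyldimethylsilyl, TIPS = triisopropylsilyl, TBDPS = tert-butyldiphenylsilyl; boron, tin, aluminium and zinc alkoxides that are only protonated in the aqueous work-up are not numbered; Cp ligands are drawn η1 in SMILES; the reagent-controlled facial senses in steps 1, 5, 9 and 13 are assigned from the usual selectivity models and should be confirmed on the first intermediates.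

## Route

**Allenylstannane (steps 1–3)**

Step 1
Reactants: 1 pent-3-yn-2-one
Product: 2 (2S)-pent-3-yn-2-ol
Conditions: RuCl[(S,S)-TsDPEN](p-cymene) (0.5 mol%), i-PrOH, rt
Reagents that add atoms: none
Why: Noyori asymmetric transfer hydrogenation of an ynone, where the alkynyl group takes the place of the aryl group in the Ru–H/N–H transition state, so the (S,S)-catalyst gives the (S)-carbinol in high ee.

Step 2
Reactants: 2 (2S)-pent-3-yn-2-ol
Product: 3 (2S)-pent-3-yn-2-yl methanesulfonate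
Conditions: MsCl, Et3N, CH2Cl2, −78 → 0 °C
Reagents that add atoms: methanesulfonyl chloride CS(=O)(=O)Cl
Why: O-sulfonylation leaves the C–O bond and the stereocentre untouched.

Step 3
Reactants: 3 (2S)-pent-3-yn-2-yl methanesulfonate
Product: 4 (M)-tributyl(penta-2,3-dien-2-yl)stannane
Conditions: Bu3SnH, LDA, THF, 0 °C; CuBr·SMe2, −78 °C; then 3, −78 °C
Reagents that add atoms: tributyltin hydride CCCC[SnH](CCCC)CCCC
Why: anti-SN2′ displacement by the stannylcuprate converts the (S) carbinol centre into the (M) allene axis with full chirality transfer.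

**C8–C21 fragment (steps 4–14)**

Step 4
Reactants: 5 3-bromo-5-hydroxybenzaldehyde
Product: 6 3-bromo-5-[(triisopropylsilyl)oxy]benzaldehyde
Conditions: TIPSCl, imidazole, DMF, rt
Reagents that add atoms: chlorotri(propan-2-yl)silane CC(C)[Si](Cl)(C(C)C)C(C)C
Why: phenol silylation gives a bulky aryl silyl ether that tolerates the later Lewis-acid, organometallic and anhydrous-base steps.

Step 5
Reactants: 6 3-bromo-5-[(triisopropylsilyl)oxy]benzaldehyde
Product: 7 (1R,2S)-1-Ar-2-methylbut-3-en-1-ol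
Conditions: (Z)-crotylboronic acid pinacol ester (1.3 equiv), (R)-TRIP (5 mol%), 4 Å MS, toluene, −30 °C; aq. NaHCO3
Reagents that add atoms: (Z)-crotylboronic acid pinacol ester C/C=C\CB1OC(C)(C)C(C)(C)O1
Why: chiral phosphoric acid-catalysed crotylboration through a closed chair transition state, in which the (Z)-boronate gives the 14,15-syn product and the (R)-acid directs Re-face attack (15R, hence 14S).

Step 6
Reactants: 7 (1R,2S)-1-Ar-2-methylbut-3-en-1-ol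
Product: 8 (3S,4R)-4-Ar-4-(TBSO)-3-methylbut-1-ene
Conditions: TBSOTf, 2,6-lutidine, CH2Cl2, −78 → 0 °C
Reagents that add atoms: tert-butyldimethylsilyl trifluoromethanesulfonate CC(C)(C)[Si](C)(C)OS(=O)(=O)C(F)(F)F
Why: silylation of the hindered benzylic alcohol with the reactive triflate.

Step 7
Reactants: 8 (3S,4R)-4-Ar-4-(TBSO)-3-methylbut-1-ene
Product: 10 (3S,4R)-4-Ar-4-(TBSO)-3-methylbutan-1-ol, via B-alkyl-9-BBN adduct 9 (not isolated)
Conditions: 9-BBN, THF, 0 °C → rt; then NaBO3·4H2O, THF/H2O, rt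
Reagents that add atoms: sodium perborate tetrahydrate (as NaBO3) [Na+].[O-]OB=O
Why: anti-Markovnikov hydroboration–oxidation of the terminal alkene, with perborate as a mild oxidant that spares the aryl silyl ether.

Step 8
Reactants: 10 (3S,4R)-4-Ar-4-(TBSO)-3-methylbutan-1-ol
Product: 11 (3S,4R)-4-Ar-4-(TBSO)-3-methylbutanal
Conditions: Dess–Martin periodinane, CH2Cl2, 0 °C → rt
Reagents that add atoms: none
Why: Dess–Martin oxidation stops at the aldehyde and the β-stereocentre cannot epimerise.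

Step 9
Reactants: 11 (3S,4R)-4-Ar-4-(TBSO)-3-methylbutanal
Product: 12 (4R,6S,7R)-7-Ar-7-(TBSO)-6-methylhept-1-en-4-ol
Conditions: allylSnBu3 (1.5 equiv), (R)-BINOL (20 mol%), Ti(Oi-Pr)4 (20 mol%), 4 Å MS, CH2Cl2, −20 °C; aq. NaHCO3
Reagents that add atoms: allyltributylstannane C=CC[Sn](CCCC)(CCCC)CCCC
Why: Keck asymmetric allylation, in which the (R)-BINOL–Ti Lewis acid directs Re-face attack and sets the future C12 carbinol (4R here) under catalyst control, the remote β-methyl having little influence.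

Step 10
Reactants: 12 (4R,6S,7R)-7-Ar-7-(TBSO)-6-methylhept-1-en-4-ol
Product: 13 (4R,6S,7R)-7-Ar-7-(TBSO)-4-methoxy-6-methylhept-1-ene
Conditions: MeOTf, 2,6-di-tert-butyl-4-methylpyridine, CH2Cl2, rt
Reagents that add atoms: methyl trifluoromethanesulfonate COS(=O)(=O)C(F)(F)F
Why: O-methylation under non-basic conditions, so no alkoxide is formed that could trigger silyl migration.

Step 11
Reactants: 13 (4R,6S,7R)-7-Ar-7-(TBSO)-4-methoxy-6-methylhept-1-ene
Product: 14 (2E,4S,6S,7R)-7-Ar-7-(TBSO)-4-methoxy-6-methylhept-2-ene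
Conditions: Grubbs II (5 mol%), MeOH, 60 °C
Reagents that add atoms: none
Why: the Ru–H species formed from the carbene in methanol moves the terminal double bond by one position to the more stable propenyl isomer (E/Z irrelevant) without touching C12.

Step 12
Reactants: 14 (2E,4S,6S,7R)-7-Ar-7-(TBSO)-4-methoxy-6-methylhept-2-ene
Product: 16 (2S,4S,5R)-5-Ar-5-(TBSO)-2-methoxy-4-methylpentanal, via secondary ozonide 15 (not isolated)
Conditions: O3, CH2Cl2, −78 °C (Sudan III end point); PPh3, −78 °C → rt; used crude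
Reagents that add atoms: ozone [O-][O+]=O
Why: ozonolysis with reductive work-up cleaves the only alkene to the α-methoxy aldehyde under neutral conditions that do not epimerise C12.

Step 13
Reactants: 16 (2S,4S,5R)-5-Ar-5-(TBSO)-2-methoxy-4-methylpentanal; 4 (M)-tributyl(penta-2,3-dien-2-yl)stannane
Product: 17 (1R,2S,4S,5R,6S)-1-Ar-1-(TBSO)-4-methoxy-2,6-dimethylnon-7-yn-5-ol
Conditions: 4 (1.5 equiv), BF3·OEt2, CH2Cl2, −78 °C
Reagents that add atoms: none
Why: Marshall allenylstannane addition by anti-SE2′ through an open transition state, in which the allene axis fixes 10S and the 10,11-syn relationship while non-chelating BF3 gives the Felkin–Anh 11,12-anti product (matched pair, 11R).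

Step 14
Reactants: 17 (1R,2S,4S,5R,6S)-1-Ar-1-(TBSO)-4-methoxy-2,6-dimethylnon-7-yn-5-ol
Product: 18 (1R,2S,4S,5R,6S)-1-Ar-1,5-bis(TBSO)-4-methoxy-2,6-dimethylnon-7-yne
Conditions: TBSOTf, 2,6-lutidine, CH2Cl2, 0 °C
Reagents that add atoms: tert-butyldimethylsilyl trifluoromethanesulfonate CC(C)(C)[Si](C)(C)OS(=O)(=O)C(F)(F)F
Why: silylation of the hindered C11 alcohol so that only the C7 hydroxyl is free after the fragment coupling.

**C1–C7 fragment (steps 15–21)**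

Step 15
Reactants: 19 (S)-5-oxotetrahydrofuran-2-carboxylic acid
Product: 20 (S)-5-(hydroxymethyl)dihydrofuran-2(3H)-one
Conditions: BH3·SMe2, THF, 0 °C → rt; MeOH, then H2O
Reagents that add atoms: none
Why: borane reduces the carboxylic acid chemoselectively over the lactone and the stereocentre (future C6) is not involved.

Step 16
Reactants: 20 (S)-5-(hydroxymethyl)dihydrofuran-2(3H)-one
Product: 21 (S)-5-[(TBDPSO)methyl]dihydrofuran-2(3H)-one
Conditions: TBDPSCl, imidazole, DMF, rt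
Reagents that add atoms: tert-butyl(chloro)diphenylsilane CC(C)(C)[Si](Cl)(c1ccccc1)c1ccccc1
Why: silylation of the primary alcohol.

Step 17
Reactants: 21 (S)-5-[(TBDPSO)methyl]dihydrofuran-2(3H)-one
Product: 22 (5S)-5-[(TBDPSO)methyl]tetrahydrofuran-2-ol (anomer mixture)
Conditions: DIBAL-H, CH2Cl2, −78 °C; Rochelle salt
Reagents that add atoms: none
Why: the tetrahedral aluminate is stable at −78 °C, so reduction of the lactone stops at the lactol.

Step 18
Reactants: 22 (5S)-5-[(TBDPSO)methyl]tetrahydrofuran-2-ol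
Product: 23 ethyl (2E,6S)-7-(TBDPSO)-6-hydroxy-2-methylhept-2-enoate
Conditions: Ph3P=C(Me)CO2Et, toluene, 80 °C
Reagents that add atoms: ethyl 2-(triphenyl-λ5-phosphanylidene)propanoate CCOC(=O)C(C)=P(c1ccccc1)(c1ccccc1)c1ccccc1
Why: Wittig olefination of the open hydroxy-aldehyde tautomer with a stabilised α-methyl ylide gives the (E)-trisubstituted enoate (C1–C3).

Step 19
Reactants: 23 ethyl (2E,6S)-7-(TBDPSO)-6-hydroxy-2-methylhept-2-enoate
Product: 24 ethyl (2E,6S)-7-(TBDPSO)-6-methoxy-2-methylhept-2-enoate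
Conditions: MeOTf, 2,6-di-tert-butyl-4-methylpyridine, CH2Cl2, rt
Reagents that add atoms: methyl trifluoromethanesulfonate COS(=O)(=O)C(F)(F)F
Why: non-basic O-methylation avoids the 5-exo oxa-Michael cyclisation that an alkoxide would undergo.

Step 20
Reactants: 24 ethyl (2E,6S)-7-(TBDPSO)-6-methoxy-2-methylhept-2-enoate
Product: 25 ethyl (2E,6S)-7-hydroxy-6-methoxy-2-methylhept-2-enoate
Conditions: HF·pyridine, pyridine, THF, 0 °C → rt
Reagents that add atoms: none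
Why: fluoride cleaves the Si–O bond under weakly acidic conditions that leave the enoate untouched.

Step 21
Reactants: 25 ethyl (2E,6S)-7-hydroxy-6-methoxy-2-methylhept-2-enoate
Product: 26 ethyl (2E,6S)-6-methoxy-2-methyl-7-oxohept-2-enoate
Conditions: Dess–Martin periodinane, CH2Cl2, 0 °C; used at once
Reagents that add atoms: none
Why: mild oxidation gives the α-methoxy aldehyde without epimerising C6.

**Coupling and endgame (steps 22–26)**

Step 22
Reactants: 18 (1R,2S,4S,5R,6S)-1-Ar-1,5-bis(TBSO)-4-methoxy-2,6-dimethylnon-7-yne; 26 ethyl (2E,6S)-6-methoxy-2-methyl-7-oxohept-2-enoate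
Product: 29 ethyl (2E,6S,7S,8E,10S,11R,12S,14S,15R)-15-Ar-11,15-bis(TBSO)-7-hydroxy-6,12-dimethoxy-2,8,10,14-tetramethylpentadeca-2,8-dienoate, via chloro(alkenyl)zirconocene 27 (not isolated), via methyl(alkenyl)zinc 28 (not isolated)
Conditions: Cp2Zr(H)Cl, CH2Cl2, rt → 40 °C; Me2Zn, −65 °C; then 26 (1.5 equiv), −65 → 0 °C
Reagents that add atoms: none
Why: syn-hydrozirconation places Zr on the less hindered methyl-bearing alkyne carbon (E-alkene), Zr-to-Zn transmetalation retains geometry, and the vinylzinc adds to the aldehyde through a five-membered zinc chelate with the α-methoxy group (Cram-chelate, 6,7-syn, 7S).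

Step 23
Reactants: 29 ethyl (2E,6S,7S,8E,10S,11R,12S,14S,15R)-15-Ar-11,15-bis(TBSO)-7-hydroxy-6,12-dimethoxy-2,8,10,14-tetramethylpentadeca-2,8-dienoate
Product: 30 (2E,6S,7S,8E,10S,11R,12S,14S,15R)-15-Ar-11,15-bis(TBSO)-7-hydroxy-6,12-dimethoxy-2,8,10,14-tetramethylpentadeca-2,8-dienamide
Conditions: AlMe3, NH4Cl, toluene, 0 → 50 °C
Reagents that add atoms: ammonium chloride [NH4+].[Cl-]
Why: Weinreb-type aminolysis by the aluminium amide formed in the flask converts the ester directly into the primary amide, with the 7-OH held as its aluminium alkoxide and the silyl ethers untouched.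

Step 24
Reactants: 30 (2E,6S,7S,8E,10S,11R,12S,14S,15R)-15-Ar-11,15-bis(TBSO)-7-hydroxy-6,12-dimethoxy-2,8,10,14-tetramethylpentadeca-2,8-dienamide
Product: 31 7-hydroxy macrolactam (19-membered ring; 11-OTBS; 15-OTBS; 18-OTIPS)
Conditions: CuI (1 equiv), N,N′-dimethylethylenediamine, K2CO3, toluene (2 mM), 100 °C
Reagents that add atoms: none
Why: intramolecular Goldberg amidation (Cu(I)/diamine) joins the primary amide nitrogen to the aryl bromide carbon at high dilution, the amide N–H being arylated in preference to the hindered secondary alcohol.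

Step 25
Reactants: 31 7-hydroxy macrolactam
Product: 33 7-O-carbamoyl macrolactam (11-OTBS; 15-OTBS; 18-OTIPS), via N-trichloroacetyl carbamate 32 (not isolated)
Conditions: Cl3CC(O)NCO, CH2Cl2, 0 °C; then neutral Al2O3 (moist), rt
Reagents that add atoms: trichloroacetyl isocyanate O=C=NC(=O)C(Cl)(Cl)Cl
Why: the acyl isocyanate acylates the only free hydroxyl, and hydrolysis of the N-trichloroacetyl group on neutral alumina leaves the primary carbamate without exposing the aryl silyl ether to base.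

Step 26
Reactants: 33 7-O-carbamoyl macrolactam
Product: 34 target CNP0309815.1
Conditions: TBAF, AcOH (1:1), THF, 0 → 35 °C
Reagents that add atoms: none
Why: buffered fluoride removes the aryl TIPS ether and both secondary TBS ethers, while the carbamate, the anilide and the benzylic alcohol are stable at this near-neutral pH.

## Compound list

1 | pent-3-yn-2-one | CC#CC(C)=O | starting material
2 | (2S)-pent-3-yn-2-ol | CC#C[C@H](C)O | intermediate
3 | (2S)-pent-3-yn-2-yl methanesulfonate | CC#C[C@H](C)OS(C)(=O)=O | intermediate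
4 | (M)-tributyl(penta-2,3-dien-2-yl)stannane (aR axis) | CCCC[Sn](CCCC)(CCCC)C(C)=[C@]=C([H])C | intermediate
5 | 3-bromo-5-hydroxybenzaldehyde | O=Cc1cc(O)cc(Br)c1 | starting material
6 | 3-bromo-5-[(triisopropylsilyl)oxy]benzaldehyde | O=Cc1cc(O[Si](C(C)C)(C(C)C)C(C)C)cc(Br)c1 | intermediate
7 | (1R,2S)-1-Ar-2-methylbut-3-en-1-ol | C=C[C@H](C)[C@@H](O)c1cc(O[Si](C(C)C)(C(C)C)C(C)C)cc(Br)c1 | intermediate
8 | (3S,4R)-4-Ar-4-(TBSO)-3-methylbut-1-ene | C=C[C@H](C)[C@@H](O[Si](C)(C)C(C)(C)C)c1cc(O[Si](C(C)C)(C(C)C)C(C)C)cc(Br)c1 | intermediate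
9 | B-[(3S,4R)-4-Ar-4-(TBSO)-3-methylbutyl]-9-borabicyclo[3.3.1]nonane (not isolated) | C1CCC2CCCC1B2CC[C@H](C)[C@@H](O[Si](C)(C)C(C)(C)C)c1cc(O[Si](C(C)C)(C(C)C)C(C)C)cc(Br)c1 | intermediate
10 | (3S,4R)-4-Ar-4-(TBSO)-3-methylbutan-1-ol | OCC[C@H](C)[C@@H](O[Si](C)(C)C(C)(C)C)c1cc(O[Si](C(C)C)(C(C)C)C(C)C)cc(Br)c1 | intermediate
11 | (3S,4R)-4-Ar-4-(TBSO)-3-methylbutanal | O=CC[C@H](C)[C@@H](O[Si](C)(C)C(C)(C)C)c1cc(O[Si](C(C)C)(C(C)C)C(C)C)cc(Br)c1 | intermediate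
12 | (4R,6S,7R)-7-Ar-7-(TBSO)-6-methylhept-1-en-4-ol | C=CC[C@@H](O)C[C@H](C)[C@@H](O[Si](C)(C)C(C)(C)C)c1cc(O[Si](C(C)C)(C(C)C)C(C)C)cc(Br)c1 | intermediate
13 | (4R,6S,7R)-7-Ar-7-(TBSO)-4-methoxy-6-methylhept-1-ene | C=CC[C@@H](OC)C[C@H](C)[C@@H](O[Si](C)(C)C(C)(C)C)c1cc(O[Si](C(C)C)(C(C)C)C(C)C)cc(Br)c1 | intermediate
14 | (2E,4S,6S,7R)-7-Ar-7-(TBSO)-4-methoxy-6-methylhept-2-ene | C/C=C/[C@@H](OC)C[C@H](C)[C@@H](O[Si](C)(C)C(C)(C)C)c1cc(O[Si](C(C)C)(C(C)C)C(C)C)cc(Br)c1 | intermediate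
15 | 3-methyl-5-[(1S,3S,4R)-4-Ar-4-(TBSO)-1-methoxy-3-methylbutyl]-1,2,4-trioxolane (not isolated; ring diastereomers) | CC1OOC(O1)[C@@H](OC)C[C@H](C)[C@@H](O[Si](C)(C)C(C)(C)C)c1cc(O[Si](C(C)C)(C(C)C)C(C)C)cc(Br)c1 | intermediate
16 | (2S,4S,5R)-5-Ar-5-(TBSO)-2-methoxy-4-methylpentanal | O=C[C@@H](OC)C[C@H](C)[C@@H](O[Si](C)(C)C(C)(C)C)c1cc(O[Si](C(C)C)(C(C)C)C(C)C)cc(Br)c1 | intermediate
17 | (1R,2S,4S,5R,6S)-1-Ar-1-(TBSO)-4-methoxy-2,6-dimethylnon-7-yn-5-ol | CC#C[C@H](C)[C@@H](O)[C@@H](OC)C[C@H](C)[C@@H](O[Si](C)(C)C(C)(C)C)c1cc(O[Si](C(C)C)(C(C)C)C(C)C)cc(Br)c1 | intermediate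
18 | (1R,2S,4S,5R,6S)-1-Ar-1,5-bis(TBSO)-4-methoxy-2,6-dimethylnon-7-yne | CC#C[C@H](C)[C@@H](O[Si](C)(C)C(C)(C)C)[C@@H](OC)C[C@H](C)[C@@H](O[Si](C)(C)C(C)(C)C)c1cc(O[Si](C(C)C)(C(C)C)C(C)C)cc(Br)c1 | intermediate
19 | (S)-5-oxotetrahydrofuran-2-carboxylic acid | OC(=O)[C@@H]1CCC(=O)O1 | starting material
20 | (S)-5-(hydroxymethyl)dihydrofuran-2(3H)-one | OC[C@@H]1CCC(=O)O1 | intermediate
21 | (S)-5-[(TBDPSO)methyl]dihydrofuran-2(3H)-one | CC(C)(C)[Si](OC[C@@H]1CCC(=O)O1)(c1ccccc1)c1ccccc1 | intermediate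
22 | (5S)-5-[(TBDPSO)methyl]tetrahydrofuran-2-ol (anomer mixture) | CC(C)(C)[Si](OC[C@@H]1CCC(O)O1)(c1ccccc1)c1ccccc1 | intermediate
23 | ethyl (2E,6S)-7-(TBDPSO)-6-hydroxy-2-methylhept-2-enoate | CCOC(=O)/C(C)=C/CC[C@H](O)CO[Si](c1ccccc1)(c1ccccc1)C(C)(C)C | intermediate
24 | ethyl (2E,6S)-7-(TBDPSO)-6-methoxy-2-methylhept-2-enoate | CCOC(=O)/C(C)=C/CC[C@H](OC)CO[Si](c1ccccc1)(c1ccccc1)C(C)(C)C | intermediate
25 | ethyl (2E,6S)-7-hydroxy-6-methoxy-2-methylhept-2-enoate | CCOC(=O)/C(C)=C/CC[C@H](OC)CO | intermediate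
26 | ethyl (2E,6S)-6-methoxy-2-methyl-7-oxohept-2-enoate | CCOC(=O)/C(C)=C/CC[C@H](OC)C=O | intermediate
27 | chloro[(2E,4S,5R,6S,8S,9R)-9-Ar-5,9-bis(TBSO)-6-methoxy-4,8-dimethylnon-2-en-2-yl]zirconocene (not isolated) | Cl[Zr](C1C=CC=C1)(C1C=CC=C1)/C(C)=C/[C@H](C)[C@@H](O[Si](C)(C)C(C)(C)C)[C@@H](OC)C[C@H](C)[C@@H](O[Si](C)(C)C(C)(C)C)c1cc(O[Si](C(C)C)(C(C)C)C(C)C)cc(Br)c1 | intermediate
28 | methyl[(2E,4S,5R,6S,8S,9R)-9-Ar-5,9-bis(TBSO)-6-methoxy-4,8-dimethylnon-2-en-2-yl]zinc (not isolated) | C[Zn]/C(C)=C/[C@H](C)[C@@H](O[Si](C)(C)C(C)(C)C)[C@@H](OC)C[C@H](C)[C@@H](O[Si](C)(C)C(C)(C)C)c1cc(O[Si](C(C)C)(C(C)C)C(C)C)cc(Br)c1 | intermediate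
29 | ethyl (2E,6S,7S,8E,10S,11R,12S,14S,15R)-15-Ar-11,15-bis(TBSO)-7-hydroxy-6,12-dimethoxy-2,8,10,14-tetramethylpentadeca-2,8-dienoate | CCOC(=O)/C(C)=C/CC[C@H](OC)[C@@H](O)/C(C)=C/[C@H](C)[C@@H](O[Si](C)(C)C(C)(C)C)[C@@H](OC)C[C@H](C)[C@@H](O[Si](C)(C)C(C)(C)C)c1cc(O[Si](C(C)C)(C(C)C)C(C)C)cc(Br)c1 | intermediate
30 | (2E,6S,7S,8E,10S,11R,12S,14S,15R)-15-Ar-11,15-bis(TBSO)-7-hydroxy-6,12-dimethoxy-2,8,10,14-tetramethylpentadeca-2,8-dienamide | NC(=O)/C(C)=C/CC[C@H](OC)[C@@H](O)/C(C)=C/[C@H](C)[C@@H](O[Si](C)(C)C(C)(C)C)[C@@H](OC)C[C@H](C)[C@@H](O[Si](C)(C)C(C)(C)C)c1cc(O[Si](C(C)C)(C(C)C)C(C)C)cc(Br)c1 | intermediate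
31 | 7-hydroxy macrolactam (19-membered; 11-OTBS; 15-OTBS; 18-OTIPS) | CO[C@H]1C[C@H](C)[C@@H](O[Si](C)(C)C(C)(C)C)c2cc(O[Si](C(C)C)(C(C)C)C(C)C)cc(c2)NC(=O)/C(C)=C/CC[C@H](OC)[C@@H](O)/C(C)=C/[C@H](C)[C@H]1O[Si](C)(C)C(C)(C)C | intermediate
32 | 7-O-[N-(trichloroacetyl)carbamoyl] macrolactam (not isolated) | CO[C@H]1C[C@H](C)[C@@H](O[Si](C)(C)C(C)(C)C)c2cc(O[Si](C(C)C)(C(C)C)C(C)C)cc(c2)NC(=O)/C(C)=C/CC[C@H](OC)[C@@H](OC(=O)NC(=O)C(Cl)(Cl)Cl)/C(C)=C/[C@H](C)[C@H]1O[Si](C)(C)C(C)(C)C | intermediate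
33 | 7-O-carbamoyl macrolactam (11-OTBS; 15-OTBS; 18-OTIPS) | CO[C@H]1C[C@H](C)[C@@H](O[Si](C)(C)C(C)(C)C)c2cc(O[Si](C(C)C)(C(C)C)C(C)C)cc(c2)NC(=O)/C(C)=C/CC[C@H](OC)[C@@H](OC(N)=O)/C(C)=C/[C@H](C)[C@H]1O[Si](C)(C)C(C)(C)C | intermediate
34 | CNP0309815.1 | CO[C@H]1C[C@H](C)[C@@H](O)c2cc(O)cc(c2)NC(=O)/C(C)=C/CC[C@H](OC)[C@@H](OC(N)=O)/C(C)=C/[C@H](C)[C@H]1O | target

## Step count, longest linear sequence and risks

Total step count: 26. Longest linear sequence: 16 steps (5 → 34, steps 4–14 and 22–26). The side branches are 3 steps (1 → 4) and 7 steps (19 → 26).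

Steps most likely to fail:

**Step 13 (allenylstannane addition).** The α-methoxy aldehyde 16 is epimerisable and the result depends on double stereodifferentiation with a trisubstituted allenylstannane. The fallback sets out from 16 and comes back at 18. It builds the propargylic centre by crotylboration and alkene-to-alkyne conversion. The (Z)-crotylboronate of (S,S)-diisopropyl tartrate (toluene, 4 Å MS, −78 °C; Re-face attack reinforcing the Felkin preference) gives the 10,11-syn homoallylic alcohol F1. TBSOTf/2,6-lutidine gives the bis-silyl ether F2, and ozonolysis (O3, then PPh3) gives the α-methyl aldehyde F3. Colvin homologation with lithiated trimethylsilyldiazomethane (THF, −78 → 0 °C) gives the terminal alkyne F4. Deprotonation with LDA (1.05 equiv, −78 °C) and MeI then gives 18.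

**Step 22 (hydrozirconation, zinc transmetalation, addition).** The risks are regiocontrol in the hydrometalation and the level of chelation control at C7. The fallback sets out from 18 and comes back at 29. Hydrozirconation of 18 followed by iodine gives the (E)-vinyl iodide F5. Nozaki–Hiyama–Kishi coupling (CrCl2, cat. NiCl2, DMSO) with aldehyde 26 gives the C7 carbinol as a mixture of 29 and its (7R)-epimer F6. The mixture is oxidised with Dess–Martin periodinane to the enone F7. Reduction with (S)-Me-CBS and catecholborane (alkenyl as the large group) sets 7S under reagent control and gives 29.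

**Step 24 (Cu-mediated macrolactam closure).** The risks are oligomerisation, loss of the aryl silyl ether and competing reaction at the free 7-OH. The fallback sets out from 29 and comes back at 31. It introduces the nitrogen first and closes the ring by classical amide formation. Pd2(dba)3/BINAP/Cs2CO3 coupling of 29 with benzophenone imine gives the N-aryl imine F8. Transimination with NH2OH·HCl/NaOAc in MeOH gives the aniline F9. Me3SnOH (1,2-dichloroethane, 80 °C) cleaves the ethyl ester to the amino acid F10. BOP-Cl and i-Pr2NEt in toluene at high dilution then close the 19-membered lactam to 31.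

## Further compounds

F1 | step 13 | (3S,4R,5S,7S,8R)-8-Ar-8-(TBSO)-5-methoxy-3,7-dimethyloct-1-en-4-ol | C=C[C@H](C)[C@@H](O)[C@@H](OC)C[C@H](C)[C@@H](O[Si](C)(C)C(C)(C)C)c1cc(O[Si](C(C)C)(C(C)C)C(C)C)cc(Br)c1
F2 | step 13 | (3S,4R,5S,7S,8R)-8-Ar-4,8-bis(TBSO)-5-methoxy-3,7-dimethyloct-1-ene | C=C[C@H](C)[C@@H](O[Si](C)(C)C(C)(C)C)[C@@H](OC)C[C@H](C)[C@@H](O[Si](C)(C)C(C)(C)C)c1cc(O[Si](C(C)C)(C(C)C)C(C)C)cc(Br)c1
F3 | step 13 | (2R,3R,4S,6S,7R)-7-Ar-3,7-bis(TBSO)-4-methoxy-2,6-dimethylheptanal | O=C[C@H](C)[C@@H](O[Si](C)(C)C(C)(C)C)[C@@H](OC)C[C@H](C)[C@@H](O[Si](C)(C)C(C)(C)C)c1cc(O[Si](C(C)C)(C(C)C)C(C)C)cc(Br)c1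
F4 | step 13 | (1R,2S,4S,5R,6S)-1-Ar-1,5-bis(TBSO)-4-methoxy-2,6-dimethyloct-7-yne | C#C[C@H](C)[C@@H](O[Si](C)(C)C(C)(C)C)[C@@H](OC)C[C@H](C)[C@@H](O[Si](C)(C)C(C)(C)C)c1cc(O[Si](C(C)C)(C(C)C)C(C)C)cc(Br)c1
F5 | step 22 | (1R,2S,4S,5R,6S,7E)-1-Ar-1,5-bis(TBSO)-8-iodo-4-methoxy-2,6-dimethylnon-7-ene | I/C(C)=C/[C@H](C)[C@@H](O[Si](C)(C)C(C)(C)C)[C@@H](OC)C[C@H](C)[C@@H](O[Si](C)(C)C(C)(C)C)c1cc(O[Si](C(C)C)(C(C)C)C(C)C)cc(Br)c1
F6 | step 22 | ethyl (2E,6S,7R,8E,10S,11R,12S,14S,15R)-15-Ar-11,15-bis(TBSO)-7-hydroxy-6,12-dimethoxy-2,8,10,14-tetramethylpentadeca-2,8-dienoate (7-epimer of 29) | CCOC(=O)/C(C)=C/CC[C@H](OC)[C@H](O)/C(C)=C/[C@H](C)[C@@H](O[Si](C)(C)C(C)(C)C)[C@@H](OC)C[C@H](C)[C@@H](O[Si](C)(C)C(C)(C)C)c1cc(O[Si](C(C)C)(C(C)C)C(C)C)cc(Br)c1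
F7 | step 22 | ethyl (2E,6S,8E,10S,11R,12S,14S,15R)-15-Ar-11,15-bis(TBSO)-6,12-dimethoxy-2,8,10,14-tetramethyl-7-oxopentadeca-2,8-dienoate | CCOC(=O)/C(C)=C/CC[C@H](OC)C(=O)/C(C)=C/[C@H](C)[C@@H](O[Si](C)(C)C(C)(C)C)[C@@H](OC)C[C@H](C)[C@@H](O[Si](C)(C)C(C)(C)C)c1cc(O[Si](C(C)C)(C(C)C)C(C)C)cc(Br)c1
F8 | step 24 | ethyl ester 29 with Br replaced by N=CPh2 (N-aryl benzophenone imine) | CCOC(=O)/C(C)=C/CC[C@H](OC)[C@@H](O)/C(C)=C/[C@H](C)[C@@H](O[Si](C)(C)C(C)(C)C)[C@@H](OC)C[C@H](C)[C@@H](O[Si](C)(C)C(C)(C)C)c1cc(O[Si](C(C)C)(C(C)C)C(C)C)cc(N=C(c2ccccc2)c2ccccc2)c1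
F9 | step 24 | ethyl ester 29 with Br replaced by NH2 (aniline) | CCOC(=O)/C(C)=C/CC[C@H](OC)[C@@H](O)/C(C)=C/[C@H](C)[C@@H](O[Si](C)(C)C(C)(C)C)[C@@H](OC)C[C@H](C)[C@@H](O[Si](C)(C)C(C)(C)C)c1cc(O[Si](C(C)C)(C(C)C)C(C)C)cc(N)c1
F10 | step 24 | (2E,6S,7S,8E,10S,11R,12S,14S,15R)-15-[3-amino-5-(TIPSO)phenyl]-11,15-bis(TBSO)-7-hydroxy-6,12-dimethoxy-2,8,10,14-tetramethylpentadeca-2,8-dienoic acid | OC(=O)/C(C)=C/CC[C@H](OC)[C@@H](O)/C(C)=C/[C@H](C)[C@@H](O[Si](C)(C)C(C)(C)C)[C@@H](OC)C[C@H](C)[C@@H](O[Si](C)(C)C(C)(C)C)c1cc(O[Si](C(C)C)(C(C)C)C(C)C)cc(N)c1
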